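The bicyclo[3.3.1]nonane-2,4,9-trione is traced back to a cyclopentanone that already holds C9 (carbonyl), C5, C6, C7 and C8. Everything rests on the C1–C9 bond: a diketene annulation on the C5 enolate forms C4–C5 by acylation and then C1–C9 by intramolecular aldol addition, closing ring A (C1–C2–C3–C4–C5–C9) in one operation. The step exploits the 1,3-relationship of the C9 ketone to the C2 carbonyl and the C2/C4 β-diketone, which together are a masked diketene. The precursor is a 2,2,3,5-tetrasubstituted cyclopentanone; a later oxidative 1,2-shift of C8 from C9 to C1 expands it to ring B. An asymmetric CuH reduction sets C7, which controls C8, C5 and C1.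

Key step: step 6

Remark on locants: C1–C9 are those of the bicyclo[3.3.1]nonane core of the target (C1 and C5 bridgeheads, C2 and C9 carbonyls, C3 aroyl-bearing, C4 enol carbon, C6 CH2, C7 CH–geranyl, C8 C(CH3)(homoprenyl)) and denote the same atoms in every precursor. Geranyl = (2E)-3,7-dimethylocta-2,6-dien-1-yl, prenyl = 3-methylbut-2-en-1-yl, homoprenyl = 4-methylpent-3-en-1-yl.

Assumption: the CuH reduction of step 2 is taken to follow the sense of induction usual for 3-alkylcyclopent-2-enones with (R)-p-tol-BINAP; if the opposite sense is found, (S)-p-tol-BINAP is used.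

Step 1
Reactants: 1 geranyl chloride; 2 3-ethoxycyclopent-2-en-1-one
Product: 5 3-geranylcyclopent-2-en-1-one, via geranylbarium chloride 3 (not isolated), via chlorobarium cyclopentenolate 4 (not isolated)
Conditions: Ba (activated, from BaI2 and lithium biphenylide), THF, −78 °C; then 2, −78 °C; then 1 M HCl, 0 °C
Reagents that add atoms: water, O
Why: Stork–Danheiser sequence: allylbarium reagents add 1,2 to carbonyl groups through their unsubstituted terminus with retention of the E geometry, and acid hydrolysis of the 3-ethoxy carbinol with allylic transposition should give the 3-substituted enone (no stereocenter is formed).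

Step 2
Reactants: 5 3-geranylcyclopent-2-en-1-one
Product: 8 (2S,3S)-3-geranyl-2-methylcyclopentan-1-one, via bis(enoxy)diphenylsilane 6 (not isolated), via lithium enolate 7 (not isolated)
Conditions: CuCl (5 mol %), NaOt-Bu (5 mol %), (R)-p-tol-BINAP (5 mol %), Ph2SiH2 (0.55 equiv), toluene, −20 °C; then MeLi, THF, 0 °C; then MeI, −78 to 0 °C
Reagents that add atoms: iodomethane, CI
Why: Enantioselective CuH conjugate reduction (hydrosilylation) sets C7 by catalyst-controlled hydride delivery to the β-carbon while isolated alkenes stay inert, and the regiodefined C8=C9 enolate released by methyllithium is methylated (enolate alkylation) anti to the C7 substituent.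

Step 3
Reactants: 8 (2S,3S)-3-geranyl-2-methylcyclopentan-1-one
Product: 9 [(3S)-3-geranyl-2-methylcyclopent-1-en-1-yl]oxy-trimethylsilane
Conditions: TMSCl, NaI, Et3N, MeCN, 23 °C
Reagents that add atoms: chlorotrimethylsilane, C[Si](C)(C)Cl
Why: Thermodynamic silyl enol ether formation (iodotrimethylsilane made in the flask, with triethylamine) should favour the more substituted C8=C9 enol ether, and C7, not being α to the carbonyl group, keeps its configuration.

Step 4
Reactants: 9 [(3S)-3-geranyl-2-methylcyclopent-1-en-1-yl]oxy-trimethylsilane; 10 5-bromo-2-methylpent-2-ene (homoprenyl bromide)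
Product: 12 (2S,3S)-3-geranyl-2-homoprenyl-2-methylcyclopentan-1-one, via lithium enolate 11 (not isolated)
Conditions: MeLi, THF, 0 °C; then 10, HMPA, −78 to 23 °C
Reagents that add atoms: none
Why: Regiospecific enolate alkylation: methyllithium cleaves the silyl ether to the tetrasubstituted lithium enolate, and the bromide adds to the ring face anti to the adjacent C7 geranyl group, which sets the C8 quaternary stereocenter with homoprenyl trans to geranyl.

Step 5
Reactants: 12 (2S,3S)-3-geranyl-2-homoprenyl-2-methylcyclopentan-1-one; 13 prenyl bromide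
Product: 15 (2S,3R,5RS)-3-geranyl-2-homoprenyl-2-methyl-5-prenylcyclopentan-1-one, via lithium enolate 14 (not isolated)
Conditions: LiN(i-Pr)2, THF, −78 °C; then 13, −78 to 0 °C
Reagents that add atoms: none
Why: Kinetic enolate alkylation at C5, the only enolizable position; the C5 configuration is of no consequence because this carbon is enolized again in step 6.

Step 6
Reactants: 15 (2S,3R,5RS)-3-geranyl-2-homoprenyl-2-methyl-5-prenylcyclopentan-1-one; 16 diketene
Product: 19 (1S,2R,3aR,7aR)-2-geranyl-7a-hydroxy-1-homoprenyl-1-methyl-3a-prenyl-cis-hydrindane-4,6-dione (indane numbering), via lithium enolate 17 (not isolated), via terminal acetoacetyl enolate 18 (not isolated)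
Conditions: lithium 2,2,6,6-tetramethylpiperidide, THF, −78 to 0 °C; then 16, −78 °C; AcOH quench
Reagents that add atoms: none
Why: The tetrasubstituted lithium enolate 17 attacks the lactone carbonyl of diketene through C5 (Claisen-type C-acylation, C4–C5), the β-lactone opens to the terminal methyl ketone enolate 18 (C1=C2–OLi, a regiochemistry that deprotonation of a β-diketone cannot give), and C1 adds to the C9 ketone before proton transfer to the diketonate makes the sequence irreversible. The closest known reaction type is the diketene annulation of α-substituted cyclopentanone enolates (tandem acylation–intramolecular aldol addition). Ring A (C1–C2–C3–C4–C5–C9) closes in a 6-(enolendo)-exo-trig aldol mode. C5 is set by approach of diketene to the enolate face anti to the C7 geranyl and C8 methyl groups (the face of C7–H and the homoprenyl chain), and the C9 carbinol follows from C5 because a six-membered ring can only close cis onto the cyclopentane. The step needs C- over O-acylation, which the lithium counter-ion and low temperature should favour. It also needs an aldol closure that outruns enolate equilibration, which is secured because C9 has no α-hydrogen on either side once C5 is acylated and the terminal enolate is held next to it.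

Step 7
Reactants: 19 (1S,2R,3aR,7aR)-2-geranyl-7a-hydroxy-1-homoprenyl-1-methyl-3a-prenyl-cis-hydrindane-4,6-dione
Product: 20 (1S,2R,3aR,7aR)-2-geranyl-7a-hydroxy-1-homoprenyl-4-methoxy-1-methyl-3a-prenyl-cis-hydrind-4-en-6-one
Conditions: TMSCHN2, PhMe/MeOH (4:1), 0 °C
Reagents that add atoms: trimethylsilyldiazomethane, C[Si](C)(C)C=[N+]=[N-]
Why: O-Methylation of the enolized β-diketone by diazomethane made in the flask (the tertiary hydroxyl is not acidic enough to react); the ether at the C4 oxygen is needed because it leaves C1 as the α′ position of the enone, and the C2 regioisomer expected alongside is separated and hydrolysed back to 19.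

Step 8
Reactants: 20 (1S,2R,3aR,7aR)-2-geranyl-7a-hydroxy-1-homoprenyl-4-methoxy-1-methyl-3a-prenyl-cis-hydrind-4-en-6-one
Product: 22 (1R,5S,7R,8S)-7-geranyl-8-homoprenyl-4-methoxy-8-methyl-5-prenylbicyclo[3.3.1]non-3-ene-2,9-dione, via C1 phenyliodane 21 (not isolated)
Conditions: PhI(OAc)2, KOH, MeOH, 0 °C
Reagents that add atoms: none
Why: Oxidative semipinacol ring expansion: enolization towards C1 and attack on trivalent iodine give iodane 21, and the C9 alkoxide then pushes the antiperiplanar C9–C8 bond onto C1 with loss of iodobenzene (retention at C8), which converts the cyclopentane into ring B, the carbinol into the C9 ketone and fixes C1 through the bicyclic frame.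

Step 9
Reactants: 22 (1R,5S,7R,8S)-7-geranyl-8-homoprenyl-4-methoxy-8-methyl-5-prenylbicyclo[3.3.1]non-3-ene-2,9-dione; 13 prenyl bromide
Product: 24 (1R,5S,7R,8S)-7-geranyl-8-homoprenyl-4-methoxy-8-methyl-1,5-diprenylbicyclo[3.3.1]non-3-ene-2,9-dione, via bridgehead C1 lithio species 23 (not isolated)
Conditions: LiN(i-Pr)2, THF, −78 °C; then 13, −78 to −20 °C
Reagents that add atoms: none
Why: Bridgehead enolate alkylation: C1–H is the α′ proton of the vinylogous ester and is flanked by the C2 and C9 carbonyl groups, lithiation of such bicyclo[3.3.1]nonanetrione enol ethers is established, and the electrophile can only enter exo so C1 keeps the configuration of the frame.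

Step 10
Reactants: 24 (1R,5S,7R,8S)-7-geranyl-8-homoprenyl-4-methoxy-8-methyl-1,5-diprenylbicyclo[3.3.1]non-3-ene-2,9-dione; 25 3-acetoxybenzoyl chloride
Product: 27 (1S,5S,7R,8S)-3-(3-acetoxybenzoyl)-7-geranyl-8-homoprenyl-4-methoxy-8-methyl-1,5-diprenylbicyclo[3.3.1]non-3-ene-2,9-dione, via C3 vinyllithium 26 (not isolated)
Conditions: lithium 2,2,6,6-tetramethylpiperidide, THF, −78 °C; then 25, −78 °C
Reagents that add atoms: none
Why: Directed vinylic lithiation and C-acylation: with C1 quaternary the hindered amide removes the C3–H between the carbonyl and the methoxy-bearing carbon, and the vinyllithium should react with the acid chloride much faster than with the aryl acetate.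

Step 11
Reactants: 27 (1S,5S,7R,8S)-3-(3-acetoxybenzoyl)-7-geranyl-8-homoprenyl-4-methoxy-8-methyl-1,5-diprenylbicyclo[3.3.1]non-3-ene-2,9-dione
Product: 28 target, (1S,5S,7R,8S)-7-geranyl-4-hydroxy-3-(3-hydroxybenzoyl)-8-homoprenyl-8-methyl-1,5-diprenylbicyclo[3.3.1]non-3-ene-2,9-dione
Conditions: LiOH, dioxane/H2O, 90 °C; then 1 M HCl
Reagents that add atoms: lithium hydroxide, [Li+].[OH-]
Why: Addition–elimination of hydroxide at C4 cleaves the vinylogous methyl ester and saponification removes the aryl acetate in the same pot, and acidification gives the enolized β-triketone without touching the four stereocenters, of which C1 and C5 are quaternary and C7 and C8 are not enolizable.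

Compound list
1 | geranyl chloride, (2E)-1-chloro-3,7-dimethylocta-2,6-diene | ClC/C=C(\C)CCC=C(C)C | starting material
2 | 3-ethoxycyclopent-2-en-1-one | CCOC1=CC(=O)CC1 | starting material
3 | geranylbarium chloride | Cl[Ba]C/C=C(\C)CCC=C(C)C | intermediate
4 | chlorobarium 3-ethoxy-1-geranylcyclopent-2-en-1-olate (racemic) | CCOC1=CC(O[Ba]Cl)(C/C=C(\C)CCC=C(C)C)CC1 | intermediate
5 | 3-geranylcyclopent-2-en-1-one | O=C1CCC(C/C=C(\C)CCC=C(C)C)=C1 | intermediate
6 | bis[(3S)-3-geranylcyclopent-1-en-1-yloxy]diphenylsilane | c1ccccc1[Si](c1ccccc1)(OC1=C[C@H](C/C=C(\C)CCC=C(C)C)CC1)OC1=C[C@H](C/C=C(\C)CCC=C(C)C)CC1 | intermediate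
7 | lithium (3S)-3-geranylcyclopent-1-en-1-olate | [Li]OC1=C[C@H](C/C=C(\C)CCC=C(C)C)CC1 | intermediate
8 | (2S,3S)-3-geranyl-2-methylcyclopentan-1-one (methyl trans to geranyl) | O=C1CC[C@@H](C/C=C(\C)CCC=C(C)C)[C@@H]1C | intermediate
9 | [(3S)-3-geranyl-2-methylcyclopent-1-en-1-yl]oxy-trimethylsilane | CC1=C(O[Si](C)(C)C)CC[C@H]1C/C=C(\C)CCC=C(C)C | intermediate
10 | 5-bromo-2-methylpent-2-ene (homoprenyl bromide) | BrCCC=C(C)C | starting material
11 | lithium (3S)-3-geranyl-2-methylcyclopent-1-en-1-olate | CC1=C(O[Li])CC[C@H]1C/C=C(\C)CCC=C(C)C | intermediate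
12 | (2S,3S)-3-geranyl-2-homoprenyl-2-methylcyclopentan-1-one (methyl cis, homoprenyl trans to geranyl) | O=C1CC[C@@H](C/C=C(\C)CCC=C(C)C)[C@]1(C)CCC=C(C)C | intermediate
13 | prenyl bromide, 1-bromo-3-methylbut-2-ene | BrCC=C(C)C | starting material
14 | lithium enolate of 12 (C5=C9–OLi) | [Li]OC1=CC[C@@H](C/C=C(\C)CCC=C(C)C)[C@]1(C)CCC=C(C)C | intermediate
15 | (2S,3R,5RS)-3-geranyl-2-homoprenyl-2-methyl-5-prenylcyclopentan-1-one (C5 epimers) | O=C1C(CC=C(C)C)C[C@@H](C/C=C(\C)CCC=C(C)C)[C@]1(C)CCC=C(C)C | intermediate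
16 | diketene, 4-methylideneoxetan-2-one | C=C1CC(=O)O1 | starting material
17 | lithium enolate of 15 (C5=C9–OLi) | [Li]OC1=C(CC=C(C)C)C[C@@H](C/C=C(\C)CCC=C(C)C)[C@]1(C)CCC=C(C)C | intermediate
18 | terminal lithium enolate of the C5-acetoacetyl cyclopentanone (C4 on the face of the homoprenyl group) | C=C(O[Li])CC(=O)[C@]1(CC=C(C)C)C[C@@H](C/C=C(\C)CCC=C(C)C)[C@](C)(CCC=C(C)C)C1=O | intermediate
19 | (1S,2R,3aR,7aR)-2-geranyl-7a-hydroxy-1-homoprenyl-1-methyl-3a-prenyl-cis-hydrindane-4,6-dione (indane numbering; C7a = C9, C3a = C5, C7 = C1) | O[C@@]12CC(=O)CC(=O)[C@]1(CC=C(C)C)C[C@@H](C/C=C(\C)CCC=C(C)C)[C@]2(C)CCC=C(C)C | intermediate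
20 | (1S,2R,3aR,7aR)-2-geranyl-7a-hydroxy-1-homoprenyl-4-methoxy-1-methyl-3a-prenyl-cis-hydrind-4-en-6-one | O[C@@]12CC(=O)C=C(OC)[C@]1(CC=C(C)C)C[C@@H](C/C=C(\C)CCC=C(C)C)[C@]2(C)CCC=C(C)C | intermediate
21 | C1 acetoxy(phenyl)-λ3-iodanyl derivative of 20 | O[C@@]12C([I](OC(C)=O)c3ccccc3)C(=O)C=C(OC)[C@]1(CC=C(C)C)C[C@@H](C/C=C(\C)CCC=C(C)C)[C@]2(C)CCC=C(C)C | intermediate
22 | (1R,5S,7R,8S)-7-geranyl-8-homoprenyl-4-methoxy-8-methyl-5-prenylbicyclo[3.3.1]non-3-ene-2,9-dione | CC(C)=CCC/C(C)=C/C[C@@H]1C[C@]2(CC=C(C)C)C(=O)[C@@H](C(=O)C=C2OC)[C@@]1(C)CCC=C(C)C | intermediate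
23 | C1 bridgehead lithio derivative of 22 | CC(C)=CCC/C(C)=C/C[C@@H]1C[C@]2(CC=C(C)C)C(=O)[C@@]([Li])(C(=O)C=C2OC)[C@@]1(C)CCC=C(C)C | intermediate
24 | (1R,5S,7R,8S)-7-geranyl-8-homoprenyl-4-methoxy-8-methyl-1,5-diprenylbicyclo[3.3.1]non-3-ene-2,9-dione | CC(C)=CCC/C(C)=C/C[C@@H]1C[C@]2(CC=C(C)C)C(=O)[C@@](CC=C(C)C)(C(=O)C=C2OC)[C@@]1(C)CCC=C(C)C | intermediate
25 | 3-acetoxybenzoyl chloride | CC(=O)Oc1cccc(C(Cl)=O)c1 | starting material
26 | C3 vinyllithium derived from 24 | CC(C)=CCC/C(C)=C/C[C@@H]1C[C@]2(CC=C(C)C)C(=O)[C@@](CC=C(C)C)(C(=O)C([Li])=C2OC)[C@@]1(C)CCC=C(C)C | intermediate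
27 | (1S,5S,7R,8S)-3-(3-acetoxybenzoyl)-7-geranyl-8-homoprenyl-4-methoxy-8-methyl-1,5-diprenylbicyclo[3.3.1]non-3-ene-2,9-dione | CC(C)=CCC/C(C)=C/C[C@@H]1C[C@]2(CC=C(C)C)C(=O)[C@@](CC=C(C)C)(C(=O)C(C(=O)c3cccc(OC(C)=O)c3)=C2OC)[C@@]1(C)CCC=C(C)C | intermediate
28 | (1S,5S,7R,8S)-7-geranyl-4-hydroxy-3-(3-hydroxybenzoyl)-8-homoprenyl-8-methyl-1,5-diprenylbicyclo[3.3.1]non-3-ene-2,9-dione | CC(C)=CCC/C(C)=C/C[C@@H]1C[C@]2(CC=C(C)C)C(=O)[C@@](CC=C(C)C)(C(=O)C(C(=O)c3cccc(O)c3)=C2O)[C@@]1(C)CCC=C(C)C | target

Total step count: 11. Longest linear sequence: 11 steps (the route is linear from 1 and 2).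

Steps most likely to fail

Step 6 (key step). The hindered tetrasubstituted enolate may be O-acylated by diketene, the two enolate faces may not be discriminated well enough at C5, or the aldol closure may revert before proton transfer. Fallback: starting from 15, the enolate 17 would be C-acylated with (2E)-3-methoxybut-2-enoyl chloride to give the acyclic β-methoxy enone F1. Its only acidic protons are those of the vinylogous methyl group (C1), so LiN(i-Pr)2 at −78 °C should give the dienolate, whose terminal carbon adds to the C9 ketone (vinylogous aldol addition, again closing ring A through C1–C9) to give the C2-methoxy enone F2. Aqueous HCl in THF then hydrolyses the enol ether and the route is rejoined at 19. The two bond formations are thereby separated and can be optimised one at a time.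

Step 7. Methylation may occur mainly at the less hindered C2 oxygen, so that little of the C4 ether is obtained per pass. Fallback: starting from 19, TMSOTf/Et3N would give the tris(trimethylsilyl) derivative F3, in which the dienol ether can only be C1=C2–C3=C4 because C5 is quaternary. PhI(OH)OTs in CH2Cl2 at −78 °C should attack its terminal carbon C1 and trigger the same 1,2-shift of C8, now from the C9 silyl ether, to give the bicyclic trione F4 with no enol ether in place. O-Methylation of F4 (TMSCHN2), separation, and hydrolysis of the unwanted regioisomer back to F4 rejoin the route at 22.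

Step 8. Under methanolic KOH the β-hydroxy ketone may fragment by retro-aldol cleavage, the iodane may be intercepted by methoxide (α′-methoxylation), or the ring-fusion bond C9–C5 may migrate instead of C9–C8. Fallback: starting from 20, LiN(SiMe3)2 (excess) and 2,2,2-trifluoroethyl trifluoroacetate would give the C1-trifluoroacetyl ketone F5, and mesyl azide with Et3N (detrifluoroacetylative Regitz diazo transfer) the α′-diazo ketone F6. Rh2(OAc)4 in CH2Cl2 then generates the carbene at C1, and the 1,2-shift known for β-hydroxy α-diazo ketones moves C8 from C9 to C1 and forms the C9 ketone under neutral conditions, rejoining the route at 22.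

Further compounds
F1 | step 6 | C5-[(2E)-3-methoxybut-2-enoyl] derivative of 15 (acyl group on the face of the homoprenyl group) | CO/C(C)=C/C(=O)[C@]1(CC=C(C)C)C[C@@H](C/C=C(\C)CCC=C(C)C)[C@](C)(CCC=C(C)C)C1=O
F2 | step 6 | C2-methoxy regioisomer of 20, 2-geranyl-7a-hydroxy-1-homoprenyl-6-methoxy-1-methyl-3a-prenyl-cis-hydrind-5-en-4-one | O[C@@]12CC(OC)=CC(=O)[C@]1(CC=C(C)C)C[C@@H](C/C=C(\C)CCC=C(C)C)[C@]2(C)CCC=C(C)C
F3 | step 7 | tris(trimethylsilyl) derivative of 19 (C9 silyl ether and C1=C2–C3=C4 bis(silyl) dienol ether) | C[Si](C)(C)O[C@@]12C=C(O[Si](C)(C)C)C=C(O[Si](C)(C)C)[C@]1(CC=C(C)C)C[C@@H](C/C=C(\C)CCC=C(C)C)[C@]2(C)CCC=C(C)C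
F4 | step 7 | (1R,5S,7R,8S)-7-geranyl-8-homoprenyl-8-methyl-5-prenylbicyclo[3.3.1]nonane-2,4,9-trione | CC(C)=CCC/C(C)=C/C[C@@H]1C[C@]2(CC=C(C)C)C(=O)[C@@H](C(=O)CC2=O)[C@@]1(C)CCC=C(C)C
F5 | step 8 | C1-trifluoroacetyl derivative of 20 | O[C@@]12C(C(=O)C(F)(F)F)C(=O)C=C(OC)[C@]1(CC=C(C)C)C[C@@H](C/C=C(\C)CCC=C(C)C)[C@]2(C)CCC=C(C)C
F6 | step 8 | C1-diazo derivative of 20 (α′-diazo ketone) | O[C@@]12C(=[N+]=[N-])C(=O)C=C(OC)[C@]1(CC=C(C)C)C[C@@H](C/C=C(\C)CCC=C(C)C)[C@]2(C)CCC=C(C)C
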